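**Strategy.** Ring A is numbered C1 (CH bearing the dienyl chain), C2 (methyl-bearing alkene carbon), C3, C4, C5 (carbinol) and C6 (gem-dimethyl carbon). The plan rests on cutting C1–C2 and C5–C6: the vicinal pair C6/C1 is a masked 1,2-bis(allyl) nucleophile, C5/C2 the carbonyl carbons of a 1,4-keto aldehyde. A tandem double allylboration of 4-oxopentanal with the enantioenriched 1,2-bis(boronate) of 4-methylpenta-1,3-diene forms both bonds, closes ring A and sets C5 and C1. A bridging C1/C5 lactone then directs dehydration to C2=C3. The derived alkenylboronate is joined by Suzuki coupling to a (Z)-iodoalkenyl epoxycyclohexenediol (ring B), made from a dimethoxyarene by oxidation, hydroxyl-directed epoxidation and reduction.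

Key step: step 2

Atom labels used below: chain C7–C11 (C11 = carbinol), ring B C12 (quaternary epoxide carbon), C13 (epoxide CH), C14 (CHOH), C15 (alkene carbon bearing C18H2OH), C16 (=CH), C17 (CHOH). "Bpin" = 4,4,5,5-tetramethyl-1,3,2-dioxaborolan-2-yl.

In step 1 whichever antipode of the TADDOL-derived phosphonite delivers the (R)-bis(boronate) 3 is used.

**Fragment A (ring A)**

Step 1
Reactants: 1 4-methylpenta-1,3-diene; 2 bis(pinacolato)diboron
Product: 3 (R)-2,2'-(4-methylpent-3-ene-1,2-diyl)bis(4,4,5,5-tetramethyl-1,3,2-dioxaborolane)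
Conditions: Pt(dba)3 (3 mol%), TADDOL-derived P-phenyl phosphonite (6 mol%, the antipode that furnishes 3), THF, 60 °C
Reagents that add atoms: none
Why: Platinum-catalysed enantioselective 1,2-diboration of a 1,3-diene; the 4,4-disubstituted diene cannot adopt the s-cis geometry needed for 1,4-addition, so B–B adds across the terminal alkene and the chiral phosphonite sets the allylic C–B stereocentre (R).

Step 2
Reactants: 3 (R)-bis(boronate); 4 4-oxopentanal
Product: 6 (1R,2R,4R)-2-ethenyl-1,3,3-trimethylcyclohexane-1,4-diol, via allylboronate keto borate 5 (not isolated)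
Conditions: toluene, 23 °C then 80 °C; then 1 M NaOH, 23 °C
Reagents that add atoms: none
Why: Tandem double allylboration of a 1,4-dicarbonyl compound by a 1,2-bis(boronate), a known reaction type: the secondary allylic boronate of 3 adds through a closed chair transition state by its gamma carbon (the CMe2 terminus, future C6) to the aldehyde of 4, and the allylic shift turns the primary boronate into the (E)-allylboronate 5, whose gamma carbon (future C1) attacks the tethered methyl ketone (future C2). Ring A is closed by this second, intramolecular allylboration, a 6-exo-trig attack on the carbonyl through a trans-fused chair–chair transition state. C5 (R) is set by chirality transfer from the boron-bearing stereocentre of 3 (CH2Bpin and the aldehyde chain equatorial in the first chair); C1 is set in the ring-closing chair, in which the C5 borate oxygen sits equatorial and the new vinyl group therefore ends cis to the C5 oxygen; the C2 carbinol (hydroxyl trans to vinyl) is removed later. The step needs the aldehyde to react before the ketone, which its higher electrophilicity secures, and the second boron to stay silent until the first addition, which holds because it is not allylic before the allylic shift. Attack at the hindered CMe2 terminus is inherent to the cyclic SE2' mechanism of allylboronates.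

Step 3
Reactants: 6 (1R,2R,4R)-2-ethenyl-1,3,3-trimethylcyclohexane-1,4-diol
Product: 8 (1R,2R,5R)-2,5-dihydroxy-2,6,6-trimethylcyclohexane-1-carbaldehyde, via ozonide 7 (not isolated)
Conditions: O3, CH2Cl2, −78 °C; then Me2S, −78 → 23 °C
Reagents that add atoms: ozone, [O-][O+]=O
Why: Ozonolysis of the only alkene with reductive work-up should give the aldehyde under neutral conditions that leave the alcohols and the alpha stereocentre C1 untouched.

Step 4
Reactants: 8 (1R,2R,5R)-2,5-dihydroxy-2,6,6-trimethylcyclohexane-1-carbaldehyde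
Product: 10 (1R,2R,5R)-2-hydroxy-2,8,8-trimethyl-6-oxabicyclo[3.2.1]octan-7-one, via bicyclic lactol 9 (not isolated)
Conditions: TEMPO (20 mol%), PhI(OAc)2, CH2Cl2, 23 °C
Reagents that add atoms: none
Why: Nitroxyl-catalysed oxidation of a lactol to a lactone: only a cis-1,3-hydroxy aldehyde can close to lactol 9, the tertiary alcohol and the neopentylic C5 hydroxyl resist the bulky oxoammonium ion, and 8 should be drained through 9, which locks the C1/C5 cis relationship.

Step 5
Reactants: 10 (1R,2R,5R)-2-hydroxy-2,8,8-trimethyl-6-oxabicyclo[3.2.1]octan-7-one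
Product: 11 (1S,5R)-2,8,8-trimethyl-6-oxabicyclo[3.2.1]oct-2-en-7-one
Conditions: SOCl2, pyridine, CH2Cl2, −20 → 0 °C
Reagents that add atoms: none
Why: E2 dehydration of the tertiary alcohol through its chlorosulfite: the axial C2–O bond is antiperiplanar to the axial C3–H, and elimination towards C1 is barred because C1 is a bridgehead (Bredt's rule), so the C2=C3 alkene should form.

Step 6
Reactants: 11 (1S,5R)-2,8,8-trimethyl-6-oxabicyclo[3.2.1]oct-2-en-7-one
Product: 12 (1S,5R)-2,8,8-trimethyl-6-oxabicyclo[3.2.1]oct-2-en-7-ol (lactol; both C7 epimers)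
Conditions: i-Bu2AlH (1.1 equiv), CH2Cl2, −78 °C; aq. KNaC4H4O6
Reagents that add atoms: none
Why: Half-reduction of a lactone by i-Bu2AlH; the tetrahedral aluminium acetal is stable at −78 °C and releases the lactol on work-up, with C1 protected as a bridgehead against epimerisation and conjugation.

Step 7
Reactants: 12 (1S,5R)-2,8,8-trimethyl-6-oxabicyclo[3.2.1]oct-2-en-7-ol
Product: 14 (1R,5S)-4,6,6-trimethyl-5-[(E)-2-Bpin-ethenyl]cyclohex-3-en-1-ol, via ring-opened hydroxy aldehyde 13 (not isolated)
Conditions: CrCl2 (8 equiv), Cl2CHBpin (2 equiv), LiI (4 equiv), THF, 23 °C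
Reagents that add atoms: 2-(dichloromethyl)-4,4,5,5-tetramethyl-1,3,2-dioxaborolane, ClC(Cl)B1OC(C)(C)C(C)(C)O1
Why: Takai–Utimoto olefination: the geminal dichromium reagent adds to the open aldehyde form 13 and anti-elimination should give the (E)-alkenylboronate (C7=C8), the non-basic medium sparing the doubly allylic C1–H.

**Fragment B (ring B)**

Step 8
Reactants: 15 (4-bromo-2,5-dimethoxyphenyl)methanol
Product: 16 [(4-bromo-2,5-dimethoxyphenyl)methoxy](tert-butyl)diphenylsilane
Conditions: TBDPSCl, imidazole, DMF, 23 °C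
Reagents that add atoms: tert-butyl(chloro)diphenylsilane, CC(C)(C)[Si](Cl)(c1ccccc1)c1ccccc1
Why: Imidazole-promoted silylation of the primary alcohol (future C18–OH) gives an ether that should survive organolithium, hydride and cerium oxidant.

Step 9
Reactants: 16 the silyl ether; 17 N-methoxy-N-methylbut-2-ynamide
Product: 19 1-[4-({[tert-butyl(diphenyl)silyl]oxy}methyl)-2,5-dimethoxyphenyl]but-2-yn-1-one, via aryllithium 18 (not isolated)
Conditions: n-BuLi, THF, −78 °C; then 17, −78 → 0 °C; aq. NH4Cl
Reagents that add atoms: none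
Why: Bromine–lithium exchange followed by acylation with a Weinreb amide, whose chelated tetrahedral adduct prevents over-addition, should give the aryl ynone (C11–C12 bond).

Step 10
Reactants: 19 the aryl ynone
Product: 20 (1S)-1-[4-({[tert-butyl(diphenyl)silyl]oxy}methyl)-2,5-dimethoxyphenyl]but-2-yn-1-ol
Conditions: (R)-2-methyl-CBS-oxazaborolidine (20 mol%), BH3·SMe2, THF, −30 °C
Reagents that add atoms: none
Why: Corey–Bakshi–Shibata reduction, in which the aryl group acts as the large and the propynyl group as the small substituent, so the (R)-catalyst should deliver the (S)-carbinol (C11).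

Step 11
Reactants: 20 the (S)-propargylic alcohol
Product: 22 (1S,2Z)-1-[4-({[tert-butyl(diphenyl)silyl]oxy}methyl)-2,5-dimethoxyphenyl]-3-iodobut-2-en-1-ol, via cyclic alkenylalanate 21 (not isolated)
Conditions: NaAlH2(OCH2CH2OMe)2, THF, 0 → 23 °C; then I2, −78 °C
Reagents that add atoms: iodine, II
Why: Hydroxyl-directed trans-hydroalumination of the propargylic alcohol places aluminium on the distal alkyne carbon cis to the carbinol carbon, and iodinolysis with retention fixes the (Z) geometry of C9=C10.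

Step 12
Reactants: 22 the (Z)-iodoalkenyl carbinol
Product: 23 2-({[tert-butyl(diphenyl)silyl]oxy}methyl)-5-[(1S,2Z)-1-hydroxy-3-iodobut-2-en-1-yl]cyclohexa-2,5-diene-1,4-dione
Conditions: (NH4)2Ce(NO3)6 (2.5 equiv), MeCN/H2O, 0 °C
Reagents that add atoms: water, O
Why: Oxidative demethylation of a 1,4-dimethoxyarene by the cerium salt should give the p-quinone rapidly at 0 °C, with the robust silyl ether, the vinyl iodide and the secondary alcohol left intact.

Step 13
Reactants: 23 the hydroxyalkyl quinone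
Product: 24 (1S,6R)-4-({[tert-butyl(diphenyl)silyl]oxy}methyl)-1-[(1S,2Z)-1-hydroxy-3-iodobut-2-en-1-yl]-7-oxabicyclo[4.1.0]hept-3-ene-2,5-dione (epoxide geometry as in the target; the descriptors differ only through priority changes)
Conditions: t-BuOOH, n-BuLi, THF, −78 → −20 °C; aq. NH4Cl
Reagents that add atoms: tert-butyl hydroperoxide, CC(C)(C)OO
Why: Hydroxyl-directed nucleophilic (Weitz–Scheffer) epoxidation: lithium bound to the C11 oxygen delivers tert-butyl peroxide to C13 of the adjacent enone only, and in the reactive rotamer C11–H eclipses the C12–C17 bond (A(1,2) strain), so oxygen should enter on the face carrying the C11–O bond and set C12 and C13 as in the target.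

Step 14
Reactants: 24 the epoxyquinone
Product: 25 (1S,2S,5R,6S)-4-({[tert-butyl(diphenyl)silyl]oxy}methyl)-1-[(1S,2Z)-1-hydroxy-3-iodobut-2-en-1-yl]-7-oxabicyclo[4.1.0]hept-3-ene-2,5-diol (same spatial arrangement at C12 as the target; the C1 descriptor is S only because of the iodine)
Conditions: i-Bu2AlH (5 equiv), THF, −78 °C; aq. KNaC4H4O6
Reagents that add atoms: none
Why: 1,2-Reduction of both ketones with a coordinating aluminium hydride, which binds the epoxide oxygen and should deliver hydride on the epoxide face (at C17 the other face is also shielded by the C11 side chain), so both new hydroxyls (C14, C17) end anti to the epoxide.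

**Union and deprotection**

Step 15
Reactants: 14 the ring A alkenylboronate; 25 the ring B alkenyl iodide
Product: 26 (1R,2S,5R,6S)-4-({[tert-butyl(diphenyl)silyl]oxy}methyl)-1-{(1S,2Z,4E)-1-hydroxy-5-[(1S,5R)-5-hydroxy-2,6,6-trimethylcyclohex-2-en-1-yl]-3-methylpenta-2,4-dien-1-yl}-7-oxabicyclo[4.1.0]hept-3-ene-2,5-diol
Conditions: Pd(dppf)Cl2 (10 mol%), aq. K3PO4, THF, 23 °C
Reagents that add atoms: none
Why: Suzuki–Miyaura coupling of an alkenylboronate with an alkenyl iodide proceeds with retention at both alkenes and tolerates free hydroxyls, so the C8–C9 bond and the (7E,9Z)-diene should form under mild base that spares the epoxy alcohol.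

Step 16
Reactants: 26 the silyl ether
Product: 27 the target, (1R,2S,5R,6S)-1-{(1S,2Z,4E)-1-hydroxy-5-[(1S,5R)-5-hydroxy-2,6,6-trimethylcyclohex-2-en-1-yl]-3-methylpenta-2,4-dien-1-yl}-4-(hydroxymethyl)-7-oxabicyclo[4.1.0]hept-3-ene-2,5-diol
Conditions: Bu4NF, AcOH, THF, 0 → 23 °C
Reagents that add atoms: none
Why: Fluoride-mediated cleavage of the silyl ether, buffered with acetic acid so that the epoxy alcohols should not undergo base-induced epoxide migration.

**Compound list**

1 | 4-methylpenta-1,3-diene | CC(C)=CC=C | starting material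
2 | bis(pinacolato)diboron | CC1(C)OB(OC1(C)C)B1OC(C)(C)C(C)(C)O1 | starting material
3 | (R)-2,2'-(4-methylpent-3-ene-1,2-diyl)bis(4,4,5,5-tetramethyl-1,3,2-dioxaborolane) | CC(C)=C[C@@H](CB1OC(C)(C)C(C)(C)O1)B1OC(C)(C)C(C)(C)O1 | intermediate
4 | 4-oxopentanal | CC(=O)CCC=O | starting material
5 | (5R,7E)-6,6-dimethyl-9-Bpin-5-(Bpin-oxy)non-7-en-2-one | CC(=O)CC[C@@H](OB1OC(C)(C)C(C)(C)O1)C(C)(C)/C=C/CB1OC(C)(C)C(C)(C)O1 | intermediate (not isolated)
6 | (1R,2R,4R)-2-ethenyl-1,3,3-trimethylcyclohexane-1,4-diol (C4–OH cis to vinyl, C1–OH trans to vinyl) | O[C@@H]1CC[C@@](C)(O)[C@H](C=C)C1(C)C | intermediate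
7 | ozonide of 6 (1,2,4-trioxolan-3-yl in place of the vinyl group) | O[C@@H]1CC[C@@](C)(O)[C@H](C2OCOO2)C1(C)C | intermediate (not isolated)
8 | (1R,2R,5R)-2,5-dihydroxy-2,6,6-trimethylcyclohexane-1-carbaldehyde | O=C[C@H]1[C@](C)(O)CC[C@@H](O)C1(C)C | intermediate
9 | (1R,2R,5R)-2,8,8-trimethyl-6-oxabicyclo[3.2.1]octane-2,7-diol (lactol, both C7 epimers) | OC1O[C@@H]2CC[C@@](C)(O)[C@H]1C2(C)C | intermediate (not isolated)
10 | (1R,2R,5R)-2-hydroxy-2,8,8-trimethyl-6-oxabicyclo[3.2.1]octan-7-one | O=C1O[C@@H]2CC[C@@](C)(O)[C@H]1C2(C)C | intermediate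
11 | (1S,5R)-2,8,8-trimethyl-6-oxabicyclo[3.2.1]oct-2-en-7-one | O=C1O[C@@H]2CC=C(C)[C@H]1C2(C)C | intermediate
12 | (1S,5R)-2,8,8-trimethyl-6-oxabicyclo[3.2.1]oct-2-en-7-ol (lactol, both C7 epimers) | OC1O[C@@H]2CC=C(C)[C@H]1C2(C)C | intermediate
13 | (1S,5R)-5-hydroxy-2,6,6-trimethylcyclohex-2-ene-1-carbaldehyde | O=C[C@H]1C(C)=CC[C@@H](O)C1(C)C | intermediate (not isolated)
14 | (1R,5S)-4,6,6-trimethyl-5-[(E)-2-Bpin-ethenyl]cyclohex-3-en-1-ol | CC1=CC[C@@H](O)C(C)(C)[C@H]1/C=C/B1OC(C)(C)C(C)(C)O1 | intermediate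
15 | (4-bromo-2,5-dimethoxyphenyl)methanol | OCc1cc(OC)c(Br)cc1OC | starting material
16 | [(4-bromo-2,5-dimethoxyphenyl)methoxy](tert-butyl)diphenylsilane | CC(C)(C)[Si](OCc1cc(OC)c(Br)cc1OC)(c1ccccc1)c1ccccc1 | intermediate
17 | N-methoxy-N-methylbut-2-ynamide | CC#CC(=O)N(C)OC | starting material
18 | [4-({[tert-butyl(diphenyl)silyl]oxy}methyl)-2,5-dimethoxyphenyl]lithium | [Li]c1cc(OC)c(CO[Si](c2ccccc2)(c2ccccc2)C(C)(C)C)cc1OC | intermediate (not isolated)
19 | 1-[4-({[tert-butyl(diphenyl)silyl]oxy}methyl)-2,5-dimethoxyphenyl]but-2-yn-1-one | CC#CC(=O)c1cc(OC)c(CO[Si](c2ccccc2)(c2ccccc2)C(C)(C)C)cc1OC | intermediate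
20 | (1S)-1-[4-({[tert-butyl(diphenyl)silyl]oxy}methyl)-2,5-dimethoxyphenyl]but-2-yn-1-ol | CC#C[C@H](O)c1cc(OC)c(CO[Si](c2ccccc2)(c2ccccc2)C(C)(C)C)cc1OC | intermediate
21 | sodium 2,2-bis(2-methoxyethoxy)-1,2-oxaluminol-3-ene alanate from 20 (five-membered O–Al–C9=C10–C11 ring, (S) at C11) | CC1=C[C@@H](c2cc(OC)c(CO[Si](c3ccccc3)(c3ccccc3)C(C)(C)C)cc2OC)O[Al-]1(OCCOC)OCCOC.[Na+] | intermediate (not isolated)
22 | (1S,2Z)-1-[4-({[tert-butyl(diphenyl)silyl]oxy}methyl)-2,5-dimethoxyphenyl]-3-iodobut-2-en-1-ol | I/C(C)=C\[C@H](O)c1cc(OC)c(CO[Si](c2ccccc2)(c2ccccc2)C(C)(C)C)cc1OC | intermediate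
23 | 2-({[tert-butyl(diphenyl)silyl]oxy}methyl)-5-[(1S,2Z)-1-hydroxy-3-iodobut-2-en-1-yl]cyclohexa-2,5-diene-1,4-dione | I/C(C)=C\[C@H](O)C1=CC(=O)C(CO[Si](c2ccccc2)(c2ccccc2)C(C)(C)C)=CC1=O | intermediate
24 | (1S,6R)-4-({[tert-butyl(diphenyl)silyl]oxy}methyl)-1-[(1S,2Z)-1-hydroxy-3-iodobut-2-en-1-yl]-7-oxabicyclo[4.1.0]hept-3-ene-2,5-dione | I/C(C)=C\[C@H](O)[C@]12O[C@H]1C(=O)C(CO[Si](c3ccccc3)(c3ccccc3)C(C)(C)C)=CC2=O | intermediate
25 | (1S,2S,5R,6S)-4-({[tert-butyl(diphenyl)silyl]oxy}methyl)-1-[(1S,2Z)-1-hydroxy-3-iodobut-2-en-1-yl]-7-oxabicyclo[4.1.0]hept-3-ene-2,5-diol (both ring hydroxyls anti to the epoxide) | I/C(C)=C\[C@H](O)[C@]12O[C@H]1[C@H](O)C(CO[Si](c3ccccc3)(c3ccccc3)C(C)(C)C)=C[C@@H]2O | intermediate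
26 | C18 tert-butyldiphenylsilyl ether of the target | CC1=CC[C@@H](O)C(C)(C)[C@H]1/C=C/C(C)=C\[C@H](O)[C@]12O[C@H]1[C@H](O)C(CO[Si](c3ccccc3)(c3ccccc3)C(C)(C)C)=C[C@@H]2O | intermediate
27 | (1R,2S,5R,6S)-1-{(1S,2Z,4E)-1-hydroxy-5-[(1S,5R)-5-hydroxy-2,6,6-trimethylcyclohex-2-en-1-yl]-3-methylpenta-2,4-dien-1-yl}-4-(hydroxymethyl)-7-oxabicyclo[4.1.0]hept-3-ene-2,5-diol | CC1=CC[C@@H](O)C(C)(C)[C@H]1/C=C/C(C)=C\[C@H](O)[C@]12O[C@H]1[C@H](O)C(CO)=C[C@@H]2O | target

**Step count.** 16 steps in total; the longest linear sequence is 9 steps (steps 8–14, then 15 and 16; the ring A branch, steps 1–7, then 15 and 16, is equally long).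

**Steps most likely to fail, each with a fallback**

Step 2. The ring-closing allylboration onto the hindered methyl ketone may be slow, so that adduct 5 accumulates and is lost by protodeboronation. Its chair transition state carries a 1,3-diaxial methyl/methyl interaction, so face selection at C1 may also erode. The fallback sets out from 3 and returns at 11. The same tandem allylation is run with butanedial, whose second carbonyl is an unhindered aldehyde, to give (1R,2R,4R)-2-ethenyl-3,3-dimethylcyclohexane-1,4-diol F1. Ozonolysis (O3; Me2S) gives (1R,2R,5R)-2,5-dihydroxy-6,6-dimethylcyclohexane-1-carbaldehyde F2. Dess–Martin periodinane oxidises its lactol form and the C2 carbinol to (1R,5R)-8,8-dimethyl-6-oxabicyclo[3.2.1]octane-2,7-dione F3. KN(SiMe3)2 and PhNTf2 give (1R,5R)-8,8-dimethyl-7-oxo-6-oxabicyclo[3.2.1]oct-2-en-2-yl trifluoromethanesulfonate F4; only C3 can be deprotonated, because C1 is a bridgehead. Coupling with trimethylboroxine under Pd(PPh3)4 and K2CO3 installs the C2 methyl group and gives 11.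

Step 13. Control may be lost in the peroxide addition: undirected attack on the other enone alkene, attack on the wrong face through a hydrogen-bonded rotamer, or base-induced isomerisation of the hydroxyalkyl quinone to an acyl hydroquinone. The fallback sets out from 22 and returns at 24, and uses an electrophilic, metal-directed epoxidation at the bisketal level. Anodic oxidation (Pt electrodes, MeOH, KOH, 0 °C) gives (1S,2Z)-1-[4-({[tert-butyl(diphenyl)silyl]oxy}methyl)-3,3,6,6-tetramethoxycyclohexa-1,4-dien-1-yl]-3-iodobut-2-en-1-ol F5. VO(acac)2 and t-BuOOH epoxidise only the C12=C13 alkene, which is allylic to the free C11 hydroxyl, on the face fixed by A(1,2) strain, to give the corresponding 1,2-epoxide F6, whose epoxide has the configuration of 24. Aqueous CF3CO2H in CH2Cl2 at 0 °C hydrolyses both ketals to 24.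

Step 14. Facial selectivity of hydride delivery may be poor at C14, where only coordination to the epoxide steers the reagent, giving the hydroxyl syn to the epoxide. The fallback sets out from 24 and returns at 25. Substrate control is replaced by catalyst control: (R)-2-methyl-CBS-oxazaborolidine with catecholborane in toluene at −78 °C, on the model that the epoxide carbon (next to C17) and the substituted alkene carbon (next to C14) act as the large groups. One catalyst antipode then attacks the same face of both carbonyls. This fallback passes through no new compound (entry F0).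

Further compounds
F1 | step 2 | (1R,2R,4R)-2-ethenyl-3,3-dimethylcyclohexane-1,4-diol | O[C@@H]1CC[C@@H](O)[C@H](C=C)C1(C)C
F2 | step 2 | (1R,2R,5R)-2,5-dihydroxy-6,6-dimethylcyclohexane-1-carbaldehyde | O=C[C@H]1[C@H](O)CC[C@@H](O)C1(C)C
F3 | step 2 | (1R,5R)-8,8-dimethyl-6-oxabicyclo[3.2.1]octane-2,7-dione | O=C1O[C@@H]2CCC(=O)[C@H]1C2(C)C
F4 | step 2 | (1R,5R)-8,8-dimethyl-7-oxo-6-oxabicyclo[3.2.1]oct-2-en-2-yl trifluoromethanesulfonate | O=C1O[C@@H]2CC=C(OS(=O)(=O)C(F)(F)F)[C@H]1C2(C)C
F5 | step 13 | (1S,2Z)-1-[4-({[tert-butyl(diphenyl)silyl]oxy}methyl)-3,3,6,6-tetramethoxycyclohexa-1,4-dien-1-yl]-3-iodobut-2-en-1-ol | I/C(C)=C\[C@H](O)C1=CC(OC)(OC)C(CO[Si](c2ccccc2)(c2ccccc2)C(C)(C)C)=CC1(OC)OC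
F6 | step 13 | (1S,2Z)-1-[4-({[tert-butyl(diphenyl)silyl]oxy}methyl)-2,2,5,5-tetramethoxy-7-oxabicyclo[4.1.0]hept-3-en-1-yl]-3-iodobut-2-en-1-ol (epoxide configured as in 24) | I/C(C)=C\[C@H](O)[C@]12O[C@H]1C(OC)(OC)C(CO[Si](c3ccccc3)(c3ccccc3)C(C)(C)C)=CC2(OC)OC
F0 | step 14 | none | none
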